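**Plan**
- The benzene ring carries the chain at C1 and two unlike oxygens, OH at C3 and OCH3 at C5, both meta to the chain. This 1,3,5-pattern is that of a 5-substituted cyclohexane-1,3-dione whose two carbonyl carbons are constitutionally equivalent, so one methyl enol ether and one dehydrogenation give the monomethyl resorcinol with no phenol protection.
- Cuts, in retrosynthetic order: the ring dehydrogenation (phenol back to a 3-methoxycyclohex-2-enone), the acetyl C–O bond, the enol ether O–CH3 bond, then ring bonds C1–C2 and C3–C4 (a Michael and a Claisen bond; the carbon lost as CO2 sat on C2; the numbering may run either way round the ring because the dione is symmetric), and last C1–C6 as the C=C of an enone (Wittig).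
- Forward: the C14 chain of methyl 3-oxotetradecanoate is extended by three carbons to a C17 enone, the only ring is closed on it with dimethyl malonate, and that ring is aromatised in the final step.
- Stereochemistry: the one stereocentre, (R) at the acetoxy carbon, is set in step 1 by hydrogenation over RuCl2[(R)-BINAP] and is never a reacting centre afterwards. The ring stereocentres of the intermediates are left uncontrolled and disappear on aromatisation.

Key step: step 5

Remark: 9, 10 and 11 are written as keto tautomers although they should be largely enolised; 8, 9, 10 and 12–14 are expected as mixtures at the uncontrolled chain or ring centres, all of which converge on 16.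

**Step 1**
Reactants: 1 methyl 3-oxotetradecanoate
Product: 2 methyl (R)-3-hydroxytetradecanoate
Conditions: H2 (50 atm), RuCl2[(R)-BINAP] (0.1 mol %), MeOH, 50 °C
Reagents that add atoms: none
Why: Noyori asymmetric hydrogenation of a β-keto ester, in which the ester carbonyl chelates ruthenium beside the ketone and the (R)-BINAP ligand directs hydride to the face that gives the (R)-carbinol, the established sense for 3-oxoalkanoates.

**Step 2**
Reactants: 2 methyl (R)-3-hydroxytetradecanoate
Product: 3 methyl (R)-3-[(tert-butyldimethylsilyl)oxy]tetradecanoate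
Conditions: TBSCl, imidazole, DMF, rt
Reagents that add atoms: tert-butyldimethylsilyl chloride, CC(C)(C)[Si](C)(C)Cl
Why: Standard imidazole-promoted silylation of a secondary alcohol; the silyl ether is chosen because it blocks retro-aldol loss at the aldehyde stage and lactonisation onto the malonate in step 5, and it tolerates methoxide and hydroxide.

**Step 3**
Reactants: 3 methyl (R)-3-[(tert-butyldimethylsilyl)oxy]tetradecanoate
Product: 4 (R)-3-[(tert-butyldimethylsilyl)oxy]tetradecanal
Conditions: i-Bu2AlH (1.1 equiv), CH2Cl2, −78 °C; MeOH, then aq. potassium sodium tartrate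
Reagents that add atoms: none
Why: Partial reduction of a methyl ester by i-Bu2AlH, whose tetrahedral aluminium hemiacetal is stable at −78 °C and releases the aldehyde only on work-up; the aldehyde should be used crude.

**Step 4**
Reactants: 4 (R)-3-[(tert-butyldimethylsilyl)oxy]tetradecanal; 5 1-(triphenylphosphoranylidene)propan-2-one
Product: 6 (R,E)-6-[(tert-butyldimethylsilyl)oxy]heptadec-3-en-2-one
Conditions: 5 (1.3 equiv), toluene, 80 °C
Reagents that add atoms: none
Why: Wittig olefination with a stabilised, weakly basic acyl ylide, which should give the E-enone and leave the β-silyloxy aldehyde unenolised.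

**Step 5**
Reactants: 6 (R,E)-6-[(tert-butyldimethylsilyl)oxy]heptadec-3-en-2-one; 7 dimethyl malonate
Product: 9 methyl 2,4-dioxo-6-[(R)-2-[(tert-butyldimethylsilyl)oxy]tridecyl]cyclohexane-1-carboxylate, via Michael adduct 8 (not isolated)
Conditions: 7 (1.2 equiv), NaOMe (1.1 equiv), MeOH, 0 °C, then 6, rt to reflux; 1 M HCl to pH 3, 0 °C
Reagents that add atoms: none
Why: Preformed sodiomalonate adds in conjugate fashion to C4 of enone 6 to give 8; methoxide then equilibrates the enolates, and the methyl-side (C1) enolate of the ketone acylates one malonate ester carbonyl with loss of methoxide, the sequence being drawn forward by formation of the stabilised β-diketone enolate of 9. The closest known reaction type is the Michael–Claisen annulation of alk-3-en-2-ones with malonic esters to 5-substituted 1,3-dioxocyclohexane carboxylates, the classical entry to 5-alkylresorcinols. The single carbocycle closes in a 6-exo-trig mode, the enolate carbon attacking an ester carbonyl whose C=O lies outside the forming ring. The two ring stereocentres (C1 and C6 of 9) arise without control and need none, since C1 is lost with the decarboxylation and C6 becomes sp2 on aromatisation, while the silyloxy-bearing centre carries no acidic hydrogen and is untouched. The step needs 1,4-addition to outrun γ-deprotonation and vinylogous loss of the δ-silyloxy group, which the soft malonate anion, the low concentration of free methoxide and the poor silyloxide leaving group should secure; the closure is regiochemically unambiguous because the C3 enolate could only form a four-membered ring, and the silyl ether keeps the chain oxygen from lactonising onto a malonate ester.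

**Step 6**
Reactants: 9 methyl 2,4-dioxo-6-[(R)-2-[(tert-butyldimethylsilyl)oxy]tridecyl]cyclohexane-1-carboxylate
Product: 11 5-[(R)-2-[(tert-butyldimethylsilyl)oxy]tridecyl]cyclohexane-1,3-dione, via keto acid 10 (not isolated)
Conditions: NaOH (4 equiv), MeOH–H2O, reflux; then 1 M HCl to pH 3–4, 50 °C
Reagents that add atoms: none
Why: Saponification of the β-keto ester followed by decarboxylation of the β-keto acid through the usual six-membered transition state, the standard finish of a malonate annulation; the secondary silyl ether should tolerate hydroxide and the brief mildly acidic warming.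

**Step 7**
Reactants: 11 5-[(R)-2-[(tert-butyldimethylsilyl)oxy]tridecyl]cyclohexane-1,3-dione
Product: 12 5-[(R)-2-[(tert-butyldimethylsilyl)oxy]tridecyl]-3-methoxycyclohex-2-en-1-one (mixture of C5 epimers)
Conditions: Me3SiCHN2 (1.5 equiv), MeOH–toluene, 0 °C to rt
Reagents that add atoms: (trimethylsilyl)diazomethane, C[Si](C)(C)C=[N+]=[N-]
Why: O-methylation of an acidic cyclic 1,3-dione enol by a diazoalkane (protonation of the reagent, then O-alkylation of the enolate) under neutral conditions that spare the silyl ether; because the two carbonyls are constitutionally equivalent only one vinylogous ester constitution can form, and the new C5 centre is uncontrolled and later erased.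

**Step 8**
Reactants: 12 5-[(R)-2-[(tert-butyldimethylsilyl)oxy]tridecyl]-3-methoxycyclohex-2-en-1-one
Product: 13 5-[(R)-2-hydroxytridecyl]-3-methoxycyclohex-2-en-1-one (mixture of C5 epimers)
Conditions: HF·pyridine, pyridine, THF, 0 °C to rt
Reagents that add atoms: none
Why: Fluoride cleavage of the Si–O bond; the pyridine-buffered, anhydrous reagent generates neither a free alkoxide, which could add to C3 of the vinylogous ester, nor aqueous acid, which would hydrolyse the enol ether, and the alcohol is carried on without storage.

**Step 9**
Reactants: 13 5-[(R)-2-hydroxytridecyl]-3-methoxycyclohex-2-en-1-one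
Product: 14 (R)-1-(5-methoxy-3-oxocyclohex-4-en-1-yl)tridecan-2-yl acetate (mixture of ring epimers)
Conditions: Ac2O, pyridine, DMAP (cat.), CH2Cl2, 0 °C to rt
Reagents that add atoms: acetic anhydride, CC(=O)OC(C)=O
Why: DMAP-catalysed acylation of a secondary alcohol, which breaks only the O–H bond and so retains the (R) configuration; placing the acetate before the oxidation removes the alcohol from the reach of the palladium catalyst and means that the phenol is never protected.

**Step 10**
Reactants: 14 (R)-1-(5-methoxy-3-oxocyclohex-4-en-1-yl)tridecan-2-yl acetate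
Product: 16 (R)-1-(3-hydroxy-5-methoxyphenyl)tridecan-2-yl acetate, via cross-conjugated dienone 15 (not isolated)
Conditions: Pd(OCOCF3)2 (5 mol %), 2-(dimethylamino)pyridine (10 mol %), TsOH (20 mol %), O2 (1 atm), 3 Å molecular sieves, DMSO, 80 °C
Reagents that add atoms: none
Why: Palladium-catalysed aerobic dehydrogenation of a cyclohex-2-enone to a phenol: a divalent palladium enolate forms at C6, β-hydride elimination from C5 gives dienone 15, which tautomerises to the arene, and O2 returns zerovalent palladium to the divalent state; both C5 epimers converge, the acetate and the methyl ether are inert, and the sieves take up the water that could hydrolyse the enol ether.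

**Compound list**
1 | methyl 3-oxotetradecanoate | CCCCCCCCCCCC(=O)CC(=O)OC | starting material
2 | methyl (R)-3-hydroxytetradecanoate | CCCCCCCCCCC[C@H](CC(=O)OC)O | intermediate
3 | methyl (R)-3-[(tert-butyldimethylsilyl)oxy]tetradecanoate | CCCCCCCCCCC[C@H](CC(=O)OC)O[Si](C)(C)C(C)(C)C | intermediate
4 | (R)-3-[(tert-butyldimethylsilyl)oxy]tetradecanal | CCCCCCCCCCC[C@H](CC=O)O[Si](C)(C)C(C)(C)C | intermediate
5 | 1-(triphenylphosphoranylidene)propan-2-one | CC(=O)C=P(c1ccccc1)(c1ccccc1)c1ccccc1 | starting material
6 | (R,E)-6-[(tert-butyldimethylsilyl)oxy]heptadec-3-en-2-one | CCCCCCCCCCC[C@H](C/C=C/C(C)=O)O[Si](C)(C)C(C)(C)C | intermediate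
7 | dimethyl malonate | COC(=O)CC(=O)OC | starting material
8 | dimethyl 2-[(6R)-6-[(tert-butyldimethylsilyl)oxy]-2-oxoheptadecan-4-yl]propanedioate (C4 epimers, not isolated) | CCCCCCCCCCC[C@H](CC(CC(C)=O)C(C(=O)OC)C(=O)OC)O[Si](C)(C)C(C)(C)C | intermediate
9 | methyl 2,4-dioxo-6-[(R)-2-[(tert-butyldimethylsilyl)oxy]tridecyl]cyclohexane-1-carboxylate (ring epimers, largely enolised) | CCCCCCCCCCC[C@H](CC1CC(=O)CC(=O)C1C(=O)OC)O[Si](C)(C)C(C)(C)C | intermediate
10 | 2,4-dioxo-6-[(R)-2-[(tert-butyldimethylsilyl)oxy]tridecyl]cyclohexane-1-carboxylic acid (not isolated) | CCCCCCCCCCC[C@H](CC1CC(=O)CC(=O)C1C(=O)O)O[Si](C)(C)C(C)(C)C | intermediate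
11 | 5-[(R)-2-[(tert-butyldimethylsilyl)oxy]tridecyl]cyclohexane-1,3-dione | CCCCCCCCCCC[C@H](CC1CC(=O)CC(=O)C1)O[Si](C)(C)C(C)(C)C | intermediate
12 | 5-[(R)-2-[(tert-butyldimethylsilyl)oxy]tridecyl]-3-methoxycyclohex-2-en-1-one (C5 epimers) | CCCCCCCCCCC[C@H](CC1CC(=O)C=C(OC)C1)O[Si](C)(C)C(C)(C)C | intermediate
13 | 5-[(R)-2-hydroxytridecyl]-3-methoxycyclohex-2-en-1-one (C5 epimers) | CCCCCCCCCCC[C@H](CC1CC(=O)C=C(OC)C1)O | intermediate
14 | (R)-1-(5-methoxy-3-oxocyclohex-4-en-1-yl)tridecan-2-yl acetate (ring epimers) | CCCCCCCCCCC[C@H](CC1CC(=O)C=C(OC)C1)OC(C)=O | intermediate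
15 | (R)-1-(5-methoxy-3-oxocyclohexa-1,4-dien-1-yl)tridecan-2-yl acetate (not isolated) | CCCCCCCCCCC[C@H](CC1=CC(=O)C=C(OC)C1)OC(C)=O | intermediate
16 | (R)-1-(3-hydroxy-5-methoxyphenyl)tridecan-2-yl acetate (CNP0215596.1) | CCCCCCCCCCC[C@H](Cc1cc(O)cc(OC)c1)OC(C)=O | target

**Totals**
Total step count: 10. Longest linear sequence: 10 steps, from 1 to 16.

**Steps most likely to fail**

Step 10. Palladation at C6 of the electron-rich vinylogous ester may be slow, so the catalyst could aggregate to inactive palladium metal before conversion is complete. The water formed from O2 could also hydrolyse the enol ether under the acid co-catalyst, which would end in loss of the methyl group. The fallback sets out from 12 and moves the aromatisation ahead of the protecting-group exchange, using enolate selenium chemistry. Deprotonation with LiN(i-Pr)2 in THF at −78 °C and quenching with PhSeCl should give 5-[(R)-2-[(tert-butyldimethylsilyl)oxy]tridecyl]-3-methoxy-6-(phenylselanyl)cyclohex-2-en-1-one F1, with selenium trans to the C5 substituent and therefore syn to the C5 hydrogen. Oxidation with H2O2 and pyridine in CH2Cl2 at 0 °C to rt should bring about selenoxide syn-elimination and tautomerisation to 3-methoxy-5-[(R)-2-[(tert-butyldimethylsilyl)oxy]tridecyl]phenol F2. Bu4NF in THF should free 5-[(R)-2-hydroxytridecyl]-3-methoxyphenol F3. Ac2O, pyridine and DMAP should give (R)-1-(3-acetoxy-5-methoxyphenyl)tridecan-2-yl acetate F4. Pyrrolidine in CH2Cl2 at 0 °C should then cleave only the aryl acetate, which returns to the route at 16.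

Step 5. γ-Deprotonation of the enone with vinylogous β-elimination of the silyloxy group, reversal of the conjugate addition before the Claisen closure, or methanolysis of the silyl ether followed by lactonisation could drain the material. The fallback sets out from 4 and builds the same ring with the polarity of the partners exchanged. Wittig reaction of 4 with methyl (triphenylphosphoranylidene)acetate in CH2Cl2 should give methyl (R,E)-5-[(tert-butyldimethylsilyl)oxy]hexadec-2-enoate F5, which is less acidic at the γ-position than the enone. Methyl acetoacetate and NaOMe in MeOH at reflux should add to it to give dimethyl 2-acetyl-3-[(R)-2-[(tert-butyldimethylsilyl)oxy]tridecyl]pentanedioate F6, not isolated. The acetyl enolate of this adduct should close on the chain ester, and after acidification this gives 9, where the route is rejoined.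

Step 3. The aluminium hemiacetal may collapse before the quench and lead to over-reduction, and the aldehyde may lose silanol by β-elimination during isolation. The fallback sets out from 3 and separates reduction from oxidation-level adjustment. LiBH4 in THF should reduce the ester fully to (R)-3-[(tert-butyldimethylsilyl)oxy]tetradecan-1-ol F7. Dess–Martin periodinane with NaHCO3 in CH2Cl2 should then give 4, which is taken directly into step 4.

**Further compounds**
F1 | step 10 | 5-[(R)-2-[(tert-butyldimethylsilyl)oxy]tridecyl]-3-methoxy-6-(phenylselanyl)cyclohex-2-en-1-one | CCCCCCCCCCC[C@H](CC1CC(OC)=CC(=O)C1[Se]c1ccccc1)O[Si](C)(C)C(C)(C)C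
F2 | step 10 | 3-methoxy-5-[(R)-2-[(tert-butyldimethylsilyl)oxy]tridecyl]phenol | CCCCCCCCCCC[C@H](Cc1cc(O)cc(OC)c1)O[Si](C)(C)C(C)(C)C
F3 | step 10 | 5-[(R)-2-hydroxytridecyl]-3-methoxyphenol | CCCCCCCCCCC[C@H](Cc1cc(O)cc(OC)c1)O
F4 | step 10 | (R)-1-(3-acetoxy-5-methoxyphenyl)tridecan-2-yl acetate | CCCCCCCCCCC[C@H](Cc1cc(OC(C)=O)cc(OC)c1)OC(C)=O
F5 | step 5 | methyl (R,E)-5-[(tert-butyldimethylsilyl)oxy]hexadec-2-enoate | CCCCCCCCCCC[C@H](C/C=C/C(=O)OC)O[Si](C)(C)C(C)(C)C
F6 | step 5 | dimethyl 2-acetyl-3-[(R)-2-[(tert-butyldimethylsilyl)oxy]tridecyl]pentanedioate | CCCCCCCCCCC[C@H](CC(CC(=O)OC)C(C(C)=O)C(=O)OC)O[Si](C)(C)C(C)(C)C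
F7 | step 3 | (R)-3-[(tert-butyldimethylsilyl)oxy]tetradecan-1-ol | CCCCCCCCCCC[C@H](CCO)O[Si](C)(C)C(C)(C)C
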